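## The problem

Compound 22 is a linear trimer of phloroglucinol-type rings held together by two diaryl ether oxygens. Ring A is a 3,5-dihydroxyphenoxy group on C1 of ring B; ring B carries hydroxyls at C2 and C6 and, at C4, the oxygen that leads to ring C; ring C has that ether oxygen at C1, hydroxyls at C2, C4 and C6, hydrogen at C3 and bromine at C5. There is no stereocentre and no configurationally stable axis, so no stereocontrol is needed and none can be borrowed; the difficulties are connectivity and site selectivity. Both ether oxygens sit on carbons flanked by two oxygenated neighbours (C1 of ring B and C1 of ring C), which makes each ether hard to form by cross-coupling on that side. Every ring is an electron-rich trioxygenated arene with open positions activated by three oxygens (three on ring A, two on ring B, two on ring C), yet exactly one bromine must be placed, on ring C only. Because C3 and C5 of ring C become equivalent once O2, O4 and O6 are all free, the real question is "ring C and nothing else, and only once". The free heptaphenol is sensitive to base and air, the C–Br bond rules out hydrogenolysis, and an electron-rich aryl bromide can lose bromine under forcing acid, so the hydroxyls should stay masked as alkyl ethers to the last step and the halogen should arrive late and mildly. The enabling feature is the pattern of ring C itself: C6 (OH), C1 (O-aryl), C2 (O) and C3 (H) map onto the carbonyl carbon, the sp3 carbon and the two enol ether carbons of a 4-aryloxy-3-alkoxycyclobutenone, and C4 (O) and C5 onto the two carbons of an alkoxyacetylene whose second carbon can carry a silyl group as a stand-in for bromine.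

## Retrosynthesis

**22 from 21 (six O–alkyl bonds).** The last cut removes five O–CH3 bonds and one O–C2H5 bond. Alkyl ethers are preferred to benzyl ethers, whose hydrogenolysis would endanger the C–Br bond, and to silyl or acyl groups, which would not survive a peracid, hydroxide, an acid chloride, 110 °C and a bromine donor. 21 differs from 22 only by six robust alkyl groups, so every earlier intermediate is non-polar, air-stable and chromatographable. The forward step must cleave all six ethers with a boron Lewis acid without touching the diaryl ethers or the bromide.

**21 from 20 (C5–Br from C5–Si).** The C–Br bond is traced back to a C–Si bond at the same carbon. A ring C with hydrogen at both C3 and C5 would also converge on 22, since the two positions become equivalent after deprotection, but would rely on the free phenol alone to outrun rings A and B. The silyl group adds the rate advantage of ipso substitution, so the carbon that reacts first in the whole molecule lies on ring C and one equivalent of a mild bromine donor at low temperature should suffice. 20 is no simpler in skeleton, but it is the direct product of the ring-forming step. The forward step must give ipso substitution faster than any C–H bromination.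

**20 from 12 and 15 (C5–C6, C3–C4 and C6–C1 of ring C; the key cut).** Ring C is taken apart into cyclobutenone 12 and silyl ynol ether 15. Forward, 12 opens to vinylketene 16, which adds 15 to give 17; 17 passes through dienylketene 18 and dienone 19 to phenol 20. Making the ring B–ring C ether by coupling instead would need a C–O bond at a ring C carbon flanked by two oxygens, on a ring that must also carry the halogen or its precursor; here the oxygen is on the future C1 before ring C exists. Among the ways of mapping ring C onto a cyclobutenone and an alkyne, this one puts the aryloxy group on the ketene-derived carbon and the placeholder on the alkyne. The cut removes a hexasubstituted benzene ring and leaves a two-ring aryl ether with a four-carbon appendage plus a small alkyne. The forward step needs one orientation in the ketene–alkyne cycloaddition and an alkyne that survives 80–110 °C; 15 is therefore the methyl ynol ether, which has no β-hydrogen for retro-ene fragmentation.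

**15 from 13 (the C–Si bond and the triple bond).** 15 goes back to lithium acetylide 14 and a silyl chloride, and 14 to chloroacetal 13 by two base-induced eliminations. Generating the acetylide in the flask avoids handling the free, very volatile alkyne. The precursor is a bulk chemical one flask away. The forward step needs complete elimination before silylation.

**12 from 8 and 9 (two bonds of the four-membered ring).** The cyclobutenone is cut between the carbonyl carbon and the CH carbon and between the aryloxy-bearing carbon and the ethoxy-bearing carbon, the retron of a ketene–alkyne [2+2] addition. This leads to aryloxyketene 11 (from acid 8 through acid chloride 10) and ethoxyacetylene 9. No other two-bond cut gives partners that are both accessible, and the polarity of both partners fixes the orientation. The precursor is an open-chain acid. The forward step must trap a reactive aldoketene with the ynol ether before it dimerises.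

**8 from 7, and 7 from 5 and 6 (O–CH2 bond, then ester).** The acid comes from ester 7, and 7 from phenol 5 and methyl bromoacetate 6 by O-alkylation. The free oxygen of 5 is unhindered, so this is the easy side of ring B to alkylate. Two routine steps are asked for.

**5 from 3 (C4–O of ring B from C–CHO).** Phenol 5 is traced back to aldehyde 3 through formate 4 by oxidative aryl migration. Storing the C4 oxygen as a formyl group differentiates the two oxygens on C1 and C4 of ring B from the start, and it matches the functionality of commercial material. The forward step needs aryl rather than hydride migration, which the para aryloxy group favours.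

**3 from 1 and 2 (ring A–O bond at C1 of ring B).** The hindered ether is cut on the ring A side, where the carbon has no ortho substituent: syringaldehyde 1 supplies the di-ortho-substituted phenol and boronic acid 2 supplies ring A with both oxygens in place. Cutting on the ring B side would need substitution at a carbon between two methoxy groups. Both precursors are commercial. The forward step is a copper-mediated oxidative O-arylation of a phenol with two ortho substituents.

## Roads not taken

**Alternative 1:** ring A hydroxyls by late double C–H borylation and oxidation. The cut is at the two C–O bonds on C3 and C5 of ring A. The substrate would be A2, 2-bromo-4-(3,5-dimethoxy-4-phenoxyphenoxy)-1,3,5-trimethoxybenzene, with a plain phenyl ether as ring A. Borylation with [Ir(OMe)(cod)]2 and a bipyridine ligand, then oxidation of both boronates, would give A1, 5-[4-(3-bromo-2,4,6-trimethoxyphenoxy)-2,6-dimethoxyphenoxy]benzene-1,3-diol.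
- Merits: sterically governed borylation cannot touch rings B and C of A2, since every C–H there is flanked by two substituents; the aryl bromide is tolerated; ring A enters as a cheap phenyl group. Ring C enters as a symmetrical trimethoxyphenoxy unit whose monobromination has no regiochemical ambiguity, so the halogen is placed without a placeholder. The route is probably two or three steps shorter.
- Weak points: the first borylation of a monosubstituted phenyl ether divides between meta and para positions in a near-statistical way, and only meta-borylated material can reach the 3,5-pattern, so part of the most advanced intermediate is lost. A1 still needs five O-demethylations. The bromination must still favour the trimethoxy ring over ring B.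
- Comparison: in step count and simplicity of halogenation this road is at least equal. The chosen plan offers ring A oxygens bought in the right positions, no statistical late step, and a hardest ring built by neutral, metal-free chemistry with the halogen site fixed by connectivity.

**Alternative 2:** ring B closed by a triketide-type Claisen cyclisation. The cut is a C–C bond of ring B. The precursor would be A4, methyl (2E)-3-(3-bromo-2,4,6-trimethoxyphenoxy)-6-(3,5-dimethoxyphenoxy)-5-oxohex-2-enoate. Base would close its C6 enolate onto the ester and aromatise to A3, 5-(3-bromo-2,4,6-trimethoxyphenoxy)-2-(3,5-dimethoxyphenoxy)benzene-1,3-diol.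
- Merits: the hindered ring A–ring B ether is never made by coupling, because its carbon arrives as an α-aryloxy ketone carbon; the two hydroxyls of ring B appear free; bromine is again placed early on a symmetrical ring.
- Weak points: A4 contains a β-aryloxy enoate, a vinylogous carbonate from which alkoxide can expel the ring C phenoxide by addition–elimination. Its most acidic site is C4, between the enol ether and the ketone, not C6, which must react. A4 itself takes several C-acylation steps, and five methyl ethers remain to be cleaved.
- Comparison: this road is as good in avoiding the hindered coupling and in placing bromine. The chosen plan has a precedented copper-mediated arylation of a di-ortho-substituted phenol for that ether, and a ring closure under neutral thermal conditions with no base-labile aryloxide leaving group in the substrate.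

**Alternative 3:** ring C from an aryloxymalonate and an acetonedicarboxylate. The cut is at C2–C3 and C5–C6 of ring C. Double Claisen condensation of A6, dimethyl 2-[4-(3,5-dimethoxyphenoxy)-3,5-dimethoxyphenoxy]propanedioate, with A7, dimethyl 3-oxopentanedioate, would give A5, dimethyl 5-[4-(3,5-dimethoxyphenoxy)-3,5-dimethoxyphenoxy]-2,4,6-trihydroxybenzene-1,3-dicarboxylate.
- Merits: cheap classical chemistry; the three hydroxyls of ring C arrive free, so only four ethers remain at the end. After removal of the esters, ring C would be the only free phloroglucinol and by far the most nucleophilic ring, so ring selectivity of bromination comes from reactivity alone.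
- Weak points: two identical ester groups must be hydrolysed and decarboxylated. The ring then has two equivalent, equally activated positions, so stopping after one bromine depends only on the small deactivation by the first. A6 is a hindered, weakly acidic partner for a double acylation, and the free triols are air-sensitive over several operations.
- Comparison: this road is better in reagent cost and in the number of protecting groups. The chosen plan offers a single carbon that reacts faster than any other (ipso acceleration) and intermediates that stay fully masked until the end.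

Key step: step 7

## Route

Remark on the chemistry: 22 is achiral; 12, 17 and 19 each hold one sp3 stereocentre, form as racemates and lose that centre on aromatisation, so no configuration has to be set or kept.

Step 1
Reactants: 1 syringaldehyde (4-hydroxy-3,5-dimethoxybenzaldehyde); 2 3,5-dimethoxyphenylboronic acid
Product: 3 4-(3,5-dimethoxyphenoxy)-3,5-dimethoxybenzaldehyde
Conditions: Cu(OAc)2 (1.5 equiv), pyridine, 4 Å molecular sieves, CH2Cl2, dry air, rt; 2 (2.5 equiv) in portions
Reagents that add atoms: none
Why: Chan–Lam oxidative O-arylation: phenoxide and aryl group meet on copper and reductive elimination forms the ring A–O bond; the reaction type accepts phenols with two ortho substituents and tolerates the aldehyde, and the sieves limit oxidation of 2 to its phenol.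

Step 2
Reactants: 3 4-(3,5-dimethoxyphenoxy)-3,5-dimethoxybenzaldehyde
Product: 5 4-(3,5-dimethoxyphenoxy)-3,5-dimethoxyphenol, via aryl formate 4 (not isolated)
Conditions: mCPBA, CH2Cl2, 0 °C to rt; then K2CO3 (cat.), MeOH, rt
Reagents that add atoms: 3-chloroperoxybenzoic acid (mCPBA), O=C(OO)c1cccc(Cl)c1
Why: Baeyer–Villiger oxidation of an electron-rich benzaldehyde (Dakin-type): the aryl group, activated by the para aryloxy oxygen, migrates to give formate 4, which is methanolysed to the phenol; this is the routine way from 3,4,5-trialkoxybenzaldehydes to the phenols.

Step 3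
Reactants: 5 4-(3,5-dimethoxyphenoxy)-3,5-dimethoxyphenol; 6 methyl bromoacetate
Product: 7 methyl 2-[4-(3,5-dimethoxyphenoxy)-3,5-dimethoxyphenoxy]acetate
Conditions: K2CO3, acetone, reflux
Reagents that add atoms: none
Why: Williamson ether synthesis: the unhindered phenoxide of 5 displaces bromide from the α-halo ester by SN2.

Step 4
Reactants: 7 methyl 2-[4-(3,5-dimethoxyphenoxy)-3,5-dimethoxyphenoxy]acetate
Product: 8 2-[4-(3,5-dimethoxyphenoxy)-3,5-dimethoxyphenoxy]acetic acid
Conditions: LiOH·H2O, THF/H2O, rt; then 1 M HCl
Reagents that add atoms: lithium hydroxide, [Li+].[OH-]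
Why: Ester saponification by acyl substitution with hydroxide; the aryl ethers are inert.

Step 5
Reactants: 8 2-[4-(3,5-dimethoxyphenoxy)-3,5-dimethoxyphenoxy]acetic acid; 9 ethoxyacetylene
Product: 12 racemic 4-[4-(3,5-dimethoxyphenoxy)-3,5-dimethoxyphenoxy]-3-ethoxycyclobut-2-en-1-one, via acid chloride 10 (not isolated), via aryloxyketene 11 (not isolated)
Conditions: (COCl)2, DMF (cat.), CH2Cl2, 0 °C to rt, evaporate; then slow addition to 9 (3 equiv), Et3N, CH2Cl2, 0 °C to rt
Reagents that add atoms: none
Why: Dehydrochlorination of the acid chloride gives aryloxyketene 11 (as in Staudinger chemistry), and its thermal [2+2] cycloaddition with the ynol ether is the classical route to 3-ethoxycyclobutenones. The nucleophilic CH carbon of 9 bonds to the ketene carbonyl carbon and the ethoxy-bearing carbon to the ketene α-carbon, so OEt ends at C3 and the aryloxy group at C4; the new sp3 centre is racemic and is destroyed in step 7.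

Step 6
Reactants: 13 chloroacetaldehyde dimethyl acetal (2-chloro-1,1-dimethoxyethane)
Product: 15 (methoxyethynyl)trimethylsilane, via lithium methoxyacetylide 14 (not isolated)
Conditions: LiNEt2 (3.1 equiv, from Et2NH and n-BuLi), THF, 0 °C; then Me3SiCl (2.2 equiv), −78 °C to rt; distillation
Reagents that add atoms: chlorotrimethylsilane, C[Si](C)(C)Cl
Why: Two base-induced eliminations (of methanol and of HCl) turn the chloroacetal into the alkoxyalkyne, which the third equivalent of amide deprotonates; C-silylation of the acetylide is a standard quench, and the second equivalent of Me3SiCl takes up the methoxide so that it cannot cleave the alkynyl–silicon bond.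

Step 7
Reactants: 12 racemic 4-[4-(3,5-dimethoxyphenoxy)-3,5-dimethoxyphenoxy]-3-ethoxycyclobut-2-en-1-one; 15 (methoxyethynyl)trimethylsilane
Product: 20 6-[4-(3,5-dimethoxyphenoxy)-3,5-dimethoxyphenoxy]-5-ethoxy-3-methoxy-2-(trimethylsilyl)phenol, via vinylketene 16 (not isolated), via vinylcyclobutenone 17 (not isolated), via dienylketene 18 (not isolated), via cyclohexadienone 19 (not isolated)
Conditions: 15 (2.5 equiv), toluene, 80 °C then 110 °C, sealed tube, argon; chromatography on Et3N-deactivated silica
Reagents that add atoms: none
Why: Danheiser benzannulation; the closest known reaction type is the thermal annulation of cyclobutenones with alkoxy- and siloxyacetylenes. Heating should open 12 by 4π conrotatory cleavage of the bond between the carbonyl carbon and the aryloxy-bearing carbon, the aryloxy donor turning outward, to give vinylketene 16. The ketene C=C of 16 should add 15 in a [2+2] cycloaddition that forms C5–C6 (silyl-bearing alkyne carbon to ketene carbonyl carbon) and C3–C4 (ketene α-carbon to methoxy-bearing carbon) and gives 17. 17 should reopen reversibly to dienylketene 18, and the isomer with ketene and enol ether terminus cis closes the six-membered ring C by a thermally allowed disrotatory 6π electrocyclisation (bond C6–C1) to dienone 19; tautomerisation to phenol 20 makes the cascade irreversible. The one selectivity needed is the orientation of the [2+2] step: the oxygen lone pair makes the silyl-bearing carbon of 15 the nucleophilic terminus, and the positive charge building up on the other carbon is stabilised by both the α-oxygen and the β-silicon, so silicon must end at C5 between the new hydroxyl and the methoxy group. No stereocentre survives, since the sp3 carbons of 12, 17 and 19 become aromatic. The methyl ynol ether cannot fragment by a retro-ene path at this temperature, and the new phenol, flanked by SiMe3 and the aryloxy group, should be too hindered to be acylated by excess ketene.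

Step 8
Reactants: 20 6-[4-(3,5-dimethoxyphenoxy)-3,5-dimethoxyphenoxy]-5-ethoxy-3-methoxy-2-(trimethylsilyl)phenol
Product: 21 2-bromo-6-[4-(3,5-dimethoxyphenoxy)-3,5-dimethoxyphenoxy]-5-ethoxy-3-methoxyphenol
Conditions: NBS (1.0 equiv, added slowly as a solution), CH2Cl2, −78 °C to −40 °C, dark
Reagents that add atoms: N-bromosuccinimide, O=C1CCC(=O)N1Br
Why: Electrophilic ipso-bromodesilylation: attack at C5 is favoured by the ortho hydroxyl, the ortho and para alkoxy groups and β-silicon stabilisation of the arenium ion, so one equivalent at low temperature should leave C3–H and rings A and B untouched. Should some bromine enter at C3 instead, that isomer would still lead to 22, because C3 and C5 become equivalent after full deprotection and the remaining silyl group should be lost under the acid of step 9.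

Step 9
Reactants: 21 2-bromo-6-[4-(3,5-dimethoxyphenoxy)-3,5-dimethoxyphenoxy]-5-ethoxy-3-methoxyphenol
Product: 22 2-bromo-4-[4-(3,5-dihydroxyphenoxy)-3,5-dihydroxyphenoxy]benzene-1,3,5-triol (CNP0039507.0)
Conditions: BBr3 (15 equiv), CH2Cl2, −78 °C to rt; then ice-water, degassed work-up
Reagents that add atoms: none
Why: Lewis acid cleavage of aryl alkyl ethers by BBr3 (boron coordination, bromide attack at the alkyl carbon) removes the five methyl groups and the ethyl group; diaryl ether C–O bonds and the aryl bromide are not attacked, and hydrolysis frees the seven phenols.

## Compound list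

1 | syringaldehyde (4-hydroxy-3,5-dimethoxybenzaldehyde) | COc1cc(C=O)cc(OC)c1O | starting material
2 | 3,5-dimethoxyphenylboronic acid | COc1cc(OC)cc(B(O)O)c1 | starting material
3 | 4-(3,5-dimethoxyphenoxy)-3,5-dimethoxybenzaldehyde | COc1cc(C=O)cc(OC)c1Oc1cc(OC)cc(OC)c1 | intermediate
4 | 4-(3,5-dimethoxyphenoxy)-3,5-dimethoxyphenyl formate (formed in the flask, not isolated) | O=COc1cc(OC)c(Oc2cc(OC)cc(OC)c2)c(OC)c1 | intermediate
5 | 4-(3,5-dimethoxyphenoxy)-3,5-dimethoxyphenol | Oc1cc(OC)c(Oc2cc(OC)cc(OC)c2)c(OC)c1 | intermediate
6 | methyl bromoacetate | COC(=O)CBr | starting material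
7 | methyl 2-[4-(3,5-dimethoxyphenoxy)-3,5-dimethoxyphenoxy]acetate | COC(=O)COc1cc(OC)c(Oc2cc(OC)cc(OC)c2)c(OC)c1 | intermediate
8 | 2-[4-(3,5-dimethoxyphenoxy)-3,5-dimethoxyphenoxy]acetic acid | OC(=O)COc1cc(OC)c(Oc2cc(OC)cc(OC)c2)c(OC)c1 | intermediate
9 | ethoxyacetylene (ethoxyethyne) | CCOC#C | starting material
10 | 2-[4-(3,5-dimethoxyphenoxy)-3,5-dimethoxyphenoxy]acetyl chloride (not isolated) | ClC(=O)COc1cc(OC)c(Oc2cc(OC)cc(OC)c2)c(OC)c1 | intermediate
11 | 2-[4-(3,5-dimethoxyphenoxy)-3,5-dimethoxyphenoxy]ethen-1-one, the aryloxyketene (not isolated) | O=C=COc1cc(OC)c(Oc2cc(OC)cc(OC)c2)c(OC)c1 | intermediate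
12 | racemic 4-[4-(3,5-dimethoxyphenoxy)-3,5-dimethoxyphenoxy]-3-ethoxycyclobut-2-en-1-one | CCOC1=CC(=O)C1Oc1cc(OC)c(Oc2cc(OC)cc(OC)c2)c(OC)c1 | intermediate
13 | chloroacetaldehyde dimethyl acetal (2-chloro-1,1-dimethoxyethane) | COC(CCl)OC | starting material
14 | lithium methoxyacetylide (not isolated) | [Li]C#COC | intermediate
15 | (methoxyethynyl)trimethylsilane | COC#C[Si](C)(C)C | intermediate
16 | (3Z)-4-[4-(3,5-dimethoxyphenoxy)-3,5-dimethoxyphenoxy]-3-ethoxybuta-1,3-dien-1-one, the vinylketene (not isolated) | O=C=C/C(OCC)=C/Oc1cc(OC)c(Oc2cc(OC)cc(OC)c2)c(OC)c1 | intermediate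
17 | racemic 4-{(Z)-2-[4-(3,5-dimethoxyphenoxy)-3,5-dimethoxyphenoxy]-1-ethoxyethenyl}-3-methoxy-2-(trimethylsilyl)cyclobut-2-en-1-one (not isolated) | O=C1C([Si](C)(C)C)=C(OC)C1/C(OCC)=C/Oc1cc(OC)c(Oc2cc(OC)cc(OC)c2)c(OC)c1 | intermediate
18 | (3E,5Z)-6-[4-(3,5-dimethoxyphenoxy)-3,5-dimethoxyphenoxy]-5-ethoxy-3-methoxy-2-(trimethylsilyl)hexa-1,3,5-trien-1-one, the dienylketene (not isolated) | O=C=C([Si](C)(C)C)/C(OC)=C\C(OCC)=C\Oc1cc(OC)c(Oc2cc(OC)cc(OC)c2)c(OC)c1 | intermediate
19 | racemic 6-[4-(3,5-dimethoxyphenoxy)-3,5-dimethoxyphenoxy]-5-ethoxy-3-methoxy-2-(trimethylsilyl)cyclohexa-2,4-dien-1-one (not isolated) | O=C1C([Si](C)(C)C)=C(OC)C=C(OCC)C1Oc1cc(OC)c(Oc2cc(OC)cc(OC)c2)c(OC)c1 | intermediate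
20 | 6-[4-(3,5-dimethoxyphenoxy)-3,5-dimethoxyphenoxy]-5-ethoxy-3-methoxy-2-(trimethylsilyl)phenol | COc1cc(OC)cc(Oc2c(OC)cc(Oc3c(OCC)cc(OC)c([Si](C)(C)C)c3O)cc2OC)c1 | intermediate
21 | 2-bromo-6-[4-(3,5-dimethoxyphenoxy)-3,5-dimethoxyphenoxy]-5-ethoxy-3-methoxyphenol | COc1cc(OC)cc(Oc2c(OC)cc(Oc3c(OCC)cc(OC)c(Br)c3O)cc2OC)c1 | intermediate
22 | 2-bromo-4-[4-(3,5-dihydroxyphenoxy)-3,5-dihydroxyphenoxy]benzene-1,3,5-triol | Oc1cc(O)cc(Oc2c(O)cc(Oc3c(O)cc(O)c(Br)c3O)cc2O)c1 | target

## Step count and least certain steps

Total step count: 9. Longest linear sequence: 8 steps (steps 1–5 and 7–9, from 1 to 22); step 6 is a one-step side branch.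

**Step 7 (key step).** The most likely failure is a slow cycloaddition of the sterically loaded, C-silylated ynol ether 15 with vinylketene 16, so that 16 is consumed by self-condensation; loss of silicon from 20 by protodesilylation during heating or chromatography is the second risk. The fallback gives up silicon and sets out from 12. Heating 12 with the unhindered ynol ether 9 (toluene, 80 °C, sealed tube) should give 2-[4-(3,5-dimethoxyphenoxy)-3,5-dimethoxyphenoxy]-3,5-diethoxyphenol F1. One equivalent of NBS with catalytic i-Pr2NH in CH2Cl2 at −78 to 0 °C should brominate ring C, the only free phenol, mainly ortho to the hydroxyl, giving 2-bromo-6-[4-(3,5-dimethoxyphenoxy)-3,5-dimethoxyphenoxy]-3,5-diethoxyphenol F2. The para isomer 4-bromo-2-[4-(3,5-dimethoxyphenoxy)-3,5-dimethoxyphenoxy]-3,5-diethoxyphenol F3 is equally acceptable, because both open positions of ring C become the same carbon after dealkylation. BBr3 as in step 9 brings the route back at 22. The price is that ring selectivity then rests on the free phenol alone, without ipso acceleration.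

**Step 8.** The most likely failure is bromination that does not stop at the C–Si carbon: a second bromine at C3 of 21, or attack on rings A and B where NBS is locally in excess. Protodesilylation of 20 by traces of HBr, followed by slower and less ring-selective bromination, is the other risk. The fallback sets out from 20 and comes back at 21. It changes the reacting species and the mode of bromine delivery: Br2 is added to t-BuNH2 in toluene at −78 °C and 20 is then added, so that the ammonium phenoxide of 20 reacts with an N-bromoamine. The phenoxide ion pair exceeds the trialkoxy rings A and B in carbon nucleophilicity by orders of magnitude, the N-bromoamine does not attack aryl ethers at this temperature, and bromine is delivered next to the phenoxide oxygen, where silicon sits. No new compound is made.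

**Step 5.** The most likely failure is that aryloxyketene 11 dimerises or is intercepted by chloride or amine faster than it adds to the moderately nucleophilic alkyne 9; hydrolysis of the vinylogous ester 12 on silica is a second risk. The fallback sets out from phenol 5, reaches vinylketene 16 without a four-membered ring, and so comes back to the route at 16 and hence at 20.
- Alkylation of 5 with ethyl 4-chloro-3-oxobutanoate (NaH, THF) should give ethyl 4-[4-(3,5-dimethoxyphenoxy)-3,5-dimethoxyphenoxy]-3-oxobutanoate F4.
- Triethyl orthoformate with catalytic acid in ethanol should convert F4 into the enol ether ethyl (2E)-4-[4-(3,5-dimethoxyphenoxy)-3,5-dimethoxyphenoxy]-3-ethoxybut-2-enoate F5.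
- LiOH should give (2E)-4-[4-(3,5-dimethoxyphenoxy)-3,5-dimethoxyphenoxy]-3-ethoxybut-2-enoic acid F6.
- Oxalyl chloride should give (2E)-4-[4-(3,5-dimethoxyphenoxy)-3,5-dimethoxyphenoxy]-3-ethoxybut-2-enoyl chloride F7, used without isolation.
- 1,4-Dehydrochlorination of F7 with Et3N in the presence of 15, followed by warming to 80–110 °C, generates 16, a known way of making vinylketenes; the geometry of its enol ether double bond is of no consequence for ring C.

**Step 1.** The most likely failure is slow turnover with the di-ortho-substituted, electron-poor phenoxide, so that boronic acid 2 is used up by protodeboronation, homocoupling and oxidation. The fallback sets out from 1 and comes back at 3. It replaces the oxidative coupling by an Ullmann-type arylation with an aryl halide: 1 and purchased 1-iodo-3,5-dimethoxybenzene, CuI (catalytic) with picolinic acid, K3PO4, DMSO, 90 °C. No new compound is made.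

**Step 9.** The most likely failures are incomplete cleavage of the six ethers (the ethyl ether and the ring B methoxy groups next to the diaryl ether should be slowest), acid-promoted loss of bromine from the very electron-rich ring C, and oxidative loss of the free heptaphenol during isolation. The fallback sets out from 21 and comes back at 22. After BBr3 treatment the crude product is acetylated directly (Ac2O, pyridine) to 2-bromo-4-{3,5-bis(acetyloxy)-4-[3,5-bis(acetyloxy)phenoxy]phenoxy}benzene-1,3,5-triyl triacetate F8. F8 is stable on silica and can be separated from partly alkylated or debrominated material. Methanolysis (K2CO3 catalytic, degassed MeOH, 0 °C, then acidic resin) should then release 22.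

## Further compounds

F1 | step 7 | 2-[4-(3,5-dimethoxyphenoxy)-3,5-dimethoxyphenoxy]-3,5-diethoxyphenol | Oc1cc(OCC)cc(OCC)c1Oc1cc(OC)c(Oc2cc(OC)cc(OC)c2)c(OC)c1
F2 | step 7 | 2-bromo-6-[4-(3,5-dimethoxyphenoxy)-3,5-dimethoxyphenoxy]-3,5-diethoxyphenol | Oc1c(Br)c(OCC)cc(OCC)c1Oc1cc(OC)c(Oc2cc(OC)cc(OC)c2)c(OC)c1
F3 | step 7 | 4-bromo-2-[4-(3,5-dimethoxyphenoxy)-3,5-dimethoxyphenoxy]-3,5-diethoxyphenol | Oc1cc(OCC)c(Br)c(OCC)c1Oc1cc(OC)c(Oc2cc(OC)cc(OC)c2)c(OC)c1
F0 | step 8 | none | none
F4 | step 5 | ethyl 4-[4-(3,5-dimethoxyphenoxy)-3,5-dimethoxyphenoxy]-3-oxobutanoate | CCOC(=O)CC(=O)COc1cc(OC)c(Oc2cc(OC)cc(OC)c2)c(OC)c1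
F5 | step 5 | ethyl (2E)-4-[4-(3,5-dimethoxyphenoxy)-3,5-dimethoxyphenoxy]-3-ethoxybut-2-enoate | CCOC(=O)/C=C(/OCC)COc1cc(OC)c(Oc2cc(OC)cc(OC)c2)c(OC)c1
F6 | step 5 | (2E)-4-[4-(3,5-dimethoxyphenoxy)-3,5-dimethoxyphenoxy]-3-ethoxybut-2-enoic acid | OC(=O)/C=C(/OCC)COc1cc(OC)c(Oc2cc(OC)cc(OC)c2)c(OC)c1
F7 | step 5 | (2E)-4-[4-(3,5-dimethoxyphenoxy)-3,5-dimethoxyphenoxy]-3-ethoxybut-2-enoyl chloride | ClC(=O)/C=C(/OCC)COc1cc(OC)c(Oc2cc(OC)cc(OC)c2)c(OC)c1
F0 | step 1 | none | none
F8 | step 9 | 2-bromo-4-{3,5-bis(acetyloxy)-4-[3,5-bis(acetyloxy)phenoxy]phenoxy}benzene-1,3,5-triyl triacetate | CC(=O)Oc1cc(OC(C)=O)cc(Oc2c(OC(C)=O)cc(Oc3c(OC(C)=O)cc(OC(C)=O)c(Br)c3OC(C)=O)cc2OC(C)=O)c1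
A1 | alternative 1 | 5-[4-(3-bromo-2,4,6-trimethoxyphenoxy)-2,6-dimethoxyphenoxy]benzene-1,3-diol | Oc1cc(O)cc(Oc2c(OC)cc(Oc3c(OC)cc(OC)c(Br)c3OC)cc2OC)c1
A2 | alternative 1 | 2-bromo-4-(3,5-dimethoxy-4-phenoxyphenoxy)-1,3,5-trimethoxybenzene | COc1cc(OC)c(Br)c(OC)c1Oc1cc(OC)c(Oc2ccccc2)c(OC)c1
A3 | alternative 2 | 5-(3-bromo-2,4,6-trimethoxyphenoxy)-2-(3,5-dimethoxyphenoxy)benzene-1,3-diol | COc1cc(OC)cc(Oc2c(O)cc(Oc3c(OC)cc(OC)c(Br)c3OC)cc2O)c1
A4 | alternative 2 | methyl (2E)-3-(3-bromo-2,4,6-trimethoxyphenoxy)-6-(3,5-dimethoxyphenoxy)-5-oxohex-2-enoate | COC(=O)/C=C(/Oc1c(OC)cc(OC)c(Br)c1OC)CC(=O)COc1cc(OC)cc(OC)c1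
A5 | alternative 3 | dimethyl 5-[4-(3,5-dimethoxyphenoxy)-3,5-dimethoxyphenoxy]-2,4,6-trihydroxybenzene-1,3-dicarboxylate | COC(=O)c1c(O)c(Oc2cc(OC)c(Oc3cc(OC)cc(OC)c3)c(OC)c2)c(O)c(C(=O)OC)c1O
A6 | alternative 3 | dimethyl 2-[4-(3,5-dimethoxyphenoxy)-3,5-dimethoxyphenoxy]propanedioate | COC(=O)C(Oc1cc(OC)c(Oc2cc(OC)cc(OC)c2)c(OC)c1)C(=O)OC
A7 | alternative 3 | dimethyl 3-oxopentanedioate | COC(=O)CC(=O)CC(=O)OC
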